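**Retrosynthetic overview**
1. Target 12 ⇐ bis-benzyl ether 11 ⇐ bicyclic cyclopropyl ketone 8: hydrolytic opening of the cyclopropane turns the CH2 bridge into the CH2OH group and the bridgehead into the epimerisable C-3, which settles trans.
2. 8 ⇐ 1,6-enyne 7: a gold-catalysed alkyne oxidation–cyclopropanation closes the oxolane ring and the cyclopropane in one operation and creates the aryl ketone; the benzylic ether centre steers C-4.
3. 7 ⇐ rac-allylic alcohol 3 + propargylic alcohol 6: an iridium-catalysed enantioconvergent allylic etherification sets the only catalyst-controlled centre (future C-5, S).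
4. 3 ⇐ aldehyde 1 + vinylmagnesium bromide 2; 6 ⇐ aryl bromide 4 + propargyl alcohol 5 (Sonogashira).
5. Ring order: both arenes are bought; oxolane and cyclopropane form together (step 4); the cyclopropane is cleaved again (step 5).

Assumption: 1 and 4 are bought as the O-benzyl ethers (4 is otherwise one benzylation from 5-bromo-2-methoxyphenol); locants follow the target oxolane (C-3 aroyl carbon, C-4 CH2OH carbon, C-5 aryl carbon).

**Step 1**
Reactants: 1 3-(benzyloxy)-4-methoxybenzaldehyde; 2 vinylmagnesium bromide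
Product: 3 rac-1-[3-(benzyloxy)-4-methoxyphenyl]prop-2-en-1-ol
Conditions: 2 (1.2 equiv), THF, −20 → 0 °C; aq. NH4Cl
Reagents that add atoms: none
Why: Grignard 1,2-addition to an aryl aldehyde gives the racemic branched allylic alcohol, whose centre is fixed only in step 3.

**Step 2**
Reactants: 4 2-(benzyloxy)-4-bromo-1-methoxybenzene; 5 prop-2-yn-1-ol
Product: 6 3-[3-(benzyloxy)-4-methoxyphenyl]prop-2-yn-1-ol
Conditions: PdCl2(MeCN)2 (2 mol%), XPhos (6 mol%), Cs2CO3, MeCN, 75 °C
Reagents that add atoms: none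
Why: Copper-free Sonogashira coupling, with the bulky biarylphosphine making oxidative addition to the electron-rich aryl bromide fast; no stereocentre is formed.

**Step 3**
Reactants: 3 rac-1-[3-(benzyloxy)-4-methoxyphenyl]prop-2-en-1-ol; 6 3-[3-(benzyloxy)-4-methoxyphenyl]prop-2-yn-1-ol
Product: 7 (S)-2-(benzyloxy)-4-[3-({1-[3-(benzyloxy)-4-methoxyphenyl]prop-2-en-1-yl}oxy)prop-1-yn-1-yl]-1-methoxybenzene
Conditions: [Ir(cod)Cl]2 (3 mol%), BINOL–dibenzazepine phosphoramidite (P,olefin) ligand (12 mol%, the enantiomer that gives (S)-7), (BuO)2P(O)OH (20 mol%), 3 (1.3 equiv), ClCH2CH2Cl, 25 °C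
Reagents that add atoms: none
Why: Iridium-catalysed enantioconvergent allylic etherification, in which both enantiomers of 3 ionise to one π-allyl iridium complex that the primary alcohol 6 attacks at the branched benzylic terminus, so the chiral ligand sets the (S) centre that becomes C-5.

**Step 4**
Reactants: 7 (S)-enyne ether
Product: 8 [(1S,4S,5S)-4-[3-(benzyloxy)-4-methoxyphenyl]-3-oxabicyclo[3.1.0]hexan-1-yl][3-(benzyloxy)-4-methoxyphenyl]methanone
Conditions: [Au(IPr)(NTf2)] (5 mol%; IPr = 1,3-bis(2,6-diisopropylphenyl)imidazol-2-ylidene), 8-methylquinoline N-oxide (1.5 equiv), ClCH2CH2Cl, 25 °C, no acid additive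
Reagents that add atoms: 8-methylquinoline N-oxide, Cc1cccc2ccc[n+]([O-])c12
Why: Gold-catalysed alkyne oxidation–intramolecular cyclopropanation of a 1,6-enyne, in which the N-oxide attacks the alkyne activated by monovalent gold at the aryl-bearing carbon and the resulting α-oxo gold carbene cyclopropanates the tethered vinyl group, closing oxolane and cyclopropane together; the aryl group at the existing centre takes the face opposite to the new CH2 bridge, which sets C-1 and C-5 (the future C-4 configuration), and any syn isomer is removed by chromatography.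

**Step 5**
Reactants: 8 bicyclic cyclopropyl ketone
Product: 11 [(3S,4R,5S)-5-[3-(benzyloxy)-4-methoxyphenyl]-4-(hydroxymethyl)oxolan-3-yl][3-(benzyloxy)-4-methoxyphenyl]methanone, via silyl enol ether iodide 9 (not isolated), via iodo ketone 10 (not isolated)
Conditions: Me3SiI (1.2 equiv), CH2Cl2, −40 → 0 °C; then acetone–H2O, 0 °C; then Ag2CO3, 25 °C, dark; then K2CO3 (0.2 equiv), MeOH, 25 °C
Reagents that add atoms: water, O (iodotrimethylsilane, C[Si](C)(C)I, puts Si and I into 9 and 10 only)
Why: Silyl iodide ring opening of a cyclopropyl ketone (iodide attacks the unsubstituted CH2 bridge in an SN2 manner and cleaves the C-1–C-6 bond), then hydrolysis of the silyl enol ether and silver-assisted hydrolysis of the primary iodide; C-4 and C-5 are untouched, and C-3, now α to the ketone, is equilibrated by base through the enolate to the more stable 3,4-trans arrangement (the cis isomer only reaches a reversible hemiketal).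

**Step 6**
Reactants: 11 bis-benzyl ether
Product: 12 [(3S,4R,5S)-5-(3-hydroxy-4-methoxyphenyl)-4-(hydroxymethyl)oxolan-3-yl](3-hydroxy-4-methoxyphenyl)methanone
Conditions: H2 (1 atm), 10% Pd/C, EtOAc–MeOH, 25 °C, stopped after uptake of 2 equiv
Reagents that add atoms: none
Why: Hydrogenolysis of the two aryl benzyl ethers, which is much faster than cleavage of the cyclic dialkyl benzylic ether or reduction of the electron-rich aryl ketone; no stereocentre is touched.

**Compound list**
1 | 3-(benzyloxy)-4-methoxybenzaldehyde | COc1ccc(C=O)cc1OCc1ccccc1 | starting material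
2 | vinylmagnesium bromide | C=C[Mg]Br | starting material
3 | rac-1-[3-(benzyloxy)-4-methoxyphenyl]prop-2-en-1-ol | C=CC(O)c1ccc(OC)c(OCc2ccccc2)c1 | intermediate
4 | 2-(benzyloxy)-4-bromo-1-methoxybenzene | COc1ccc(Br)cc1OCc1ccccc1 | starting material
5 | prop-2-yn-1-ol | C#CCO | starting material
6 | 3-[3-(benzyloxy)-4-methoxyphenyl]prop-2-yn-1-ol | OCC#Cc1ccc(OC)c(OCc2ccccc2)c1 | intermediate
7 | (S)-2-(benzyloxy)-4-[3-({1-[3-(benzyloxy)-4-methoxyphenyl]prop-2-en-1-yl}oxy)prop-1-yn-1-yl]-1-methoxybenzene | C=C[C@H](OCC#Cc1ccc(OC)c(OCc2ccccc2)c1)c1ccc(OC)c(OCc2ccccc2)c1 | intermediate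
8 | [(1S,4S,5S)-4-[3-(benzyloxy)-4-methoxyphenyl]-3-oxabicyclo[3.1.0]hexan-1-yl][3-(benzyloxy)-4-methoxyphenyl]methanone (4-aryl anti to the cyclopropane CH2) | O=C(c1ccc(OC)c(OCc2ccccc2)c1)[C@]34CO[C@H](c5ccc(OC)c(OCc6ccccc6)c5)[C@H]3C4 | intermediate
9 | {[3-(benzyloxy)-4-methoxyphenyl][(4S,5S)-5-[3-(benzyloxy)-4-methoxyphenyl]-4-(iodomethyl)oxolan-3-ylidene]methoxy}trimethylsilane (E/Z mixture) | C[Si](C)(C)OC(c1ccc(OC)c(OCc2ccccc2)c1)=C3CO[C@H](c4ccc(OC)c(OCc5ccccc5)c4)[C@H]3CI | intermediate (not isolated)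
10 | [(4S,5S)-5-[3-(benzyloxy)-4-methoxyphenyl]-4-(iodomethyl)oxolan-3-yl][3-(benzyloxy)-4-methoxyphenyl]methanone (C-3 epimers) | O=C(c1ccc(OC)c(OCc2ccccc2)c1)C3CO[C@H](c4ccc(OC)c(OCc5ccccc5)c4)[C@H]3CI | intermediate (not isolated)
11 | [(3S,4R,5S)-5-[3-(benzyloxy)-4-methoxyphenyl]-4-(hydroxymethyl)oxolan-3-yl][3-(benzyloxy)-4-methoxyphenyl]methanone | COc1ccc(C(=O)[C@@H]2CO[C@H](c3ccc(OC)c(OCc4ccccc4)c3)[C@H]2CO)cc1OCc1ccccc1 | intermediate
12 | [(3S,4R,5S)-5-(3-hydroxy-4-methoxyphenyl)-4-(hydroxymethyl)oxolan-3-yl](3-hydroxy-4-methoxyphenyl)methanone | COc1ccc(C(=O)[C@@H]2CO[C@H](c3ccc(OC)c(O)c3)[C@H]2CO)cc1O | target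

**Totals**
Total steps: 6. Longest linear sequence: 5 (steps 1, 3, 4, 5, 6); step 2 is a one-step side branch.

**Steps most likely to fail, with fallbacks**

Step 4 (gold bicyclisation). The p-alkoxybenzylic C–H next to the ether oxygen can transfer hydride to the activated alkyne (fragmentation to an allene). The α-oxo carbene can also undergo a 1,2-hydrogen shift to a β-alkoxy enone, the electron-rich arene can attack the alkyne, and the anti/syn ratio is untested for this substrate. The fallback sets out from 7 and comes back at 11, with no carbene and no cyclopropane. Pd(OAc)2 (5 mol%), bis(pinacolato)diboron and MeOH in toluene at 50 °C effect a borylative enyne cyclisation to the alkylboronate F4 (oxolane closed, exocyclic arylidene, CH2Bpin trans to the 2-aryl group). BH3·THF then adds boron to the less substituted benzylic alkene carbon, and NaBO3 oxidises both C–B bonds to give the diol F5. MnO2 in CH2Cl2 oxidises only the benzylic alcohol to the aryl ketone, and K2CO3/MeOH brings C-3 to trans, giving 11.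

Step 5 (cyclopropane opening). Me3SiI may also cleave the benzyl ethers or ionise the p-alkoxybenzylic oxolane C–O bond. Iodide could instead open the ring-fusion bond (ring enlargement), and the iodo ketone can reclose to 8 before it is hydrolysed. The fallback sets out from 7 and comes back at 11 by a radical route. mCPBA (NaHCO3, CH2Cl2) epoxidises the terminal alkene to the epoxide F6 (the epoxide epimers are immaterial). Cp2TiCl, made from Cp2TiCl2 and Zn in THF, opens the epoxide with trivalent titanium to a β-titanoxy secondary radical, which cyclises 5-exo-dig onto the aryl alkyne; this gives the arylidene alcohol F7 with the CH2OH trans to the aryl group. Hydroboration–oxidation (BH3·THF, then NaBO3) leads to the diol F5 already described, and MnO2 followed by K2CO3/MeOH gives 11.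

Step 3 (iridium etherification). The very electron-rich alcohol 3 can ionise without the metal, which would give racemic or linear (cinnamyl) ether and erode the ee. The fallback sets out from 3 and 6 and comes back at 7. Candida antarctica lipase B with vinyl acetate in MTBE acetylates the (R)-enantiomer to the (R)-acetate F2 and leaves the (S)-alcohol F1 (at most 50%). Alcohol 6 is converted with CBr4/PPh3 (CH2Cl2, 0 °C) into the propargylic bromide F3. Williamson etherification of F1 (NaH, THF–DMF, 0 °C) with F3 gives 7.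

**Further compounds**
F1 | step 3 | (S)-1-[3-(benzyloxy)-4-methoxyphenyl]prop-2-en-1-ol | C=C[C@H](O)c1ccc(OC)c(OCc2ccccc2)c1
F2 | step 3 | (R)-1-[3-(benzyloxy)-4-methoxyphenyl]prop-2-en-1-yl acetate | C=C[C@@H](OC(C)=O)c1ccc(OC)c(OCc2ccccc2)c1
F3 | step 3 | 2-(benzyloxy)-4-(3-bromoprop-1-yn-1-yl)-1-methoxybenzene | BrCC#Cc1ccc(OC)c(OCc2ccccc2)c1
F4 | step 4 | 2-{[(2S,3S)-2-[3-(benzyloxy)-4-methoxyphenyl]-4-{[3-(benzyloxy)-4-methoxyphenyl]methylidene}oxolan-3-yl]methyl}-4,4,5,5-tetramethyl-1,3,2-dioxaborolane (alkene geometry immaterial) | COc1ccc(C=C2CO[C@H](c3ccc(OC)c(OCc4ccccc4)c3)[C@H]2CB2OC(C)(C)C(C)(C)O2)cc1OCc1ccccc1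
F5 | step 4 | [(4R,5S)-5-[3-(benzyloxy)-4-methoxyphenyl]-4-(hydroxymethyl)oxolan-3-yl][3-(benzyloxy)-4-methoxyphenyl]methanol (mixture at C-3 and at the carbinol carbon) | COc1ccc(C(O)C2CO[C@H](c3ccc(OC)c(OCc4ccccc4)c3)[C@H]2CO)cc1OCc1ccccc1
F6 | step 5 | terminal epoxide of 7, 2-(benzyloxy)-4-[3-({[3-(benzyloxy)-4-methoxyphenyl](oxiran-2-yl)methyl}oxy)prop-1-yn-1-yl]-1-methoxybenzene (benzylic centre as in 7, both epoxide epimers) | C1OC1[C@H](OCC#Cc2ccc(OC)c(OCc3ccccc3)c2)c2ccc(OC)c(OCc3ccccc3)c2
F7 | step 5 | [(2S,3R)-2-[3-(benzyloxy)-4-methoxyphenyl]-4-{[3-(benzyloxy)-4-methoxyphenyl]methylidene}oxolan-3-yl]methanol (alkene geometry immaterial) | COc1ccc(C=C2CO[C@H](c3ccc(OC)c(OCc4ccccc4)c3)[C@H]2CO)cc1OCc1ccccc1
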